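## Retrosynthetic overview

1. Target 34 ⇐ hydrogenation of alkene 33 ⇐ Julia–Kocienski union of phthalide aldehyde 14 with spiroketal PT-sulfone 31.
2. 14 ⇐ Fukuyama reduction of thioester 13 ⇐ enantioselective intramolecular oxa-Michael addition (5-exo-trig) of benzoic acid 12 onto its own enoyl thioester; this closes the lactone ring and sets C3 (R).
3. 12 ⇐ Wittig (ylide 10) on tert-butyl 2-formyl-4,6-dimethoxybenzoate 6 ⇐ 3,5-dimethoxybenzaldehyde 1 (bromination, Br–Li exchange/Boc2O).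
4. 31 ⇐ spiroketal alcohol 28 ⇐ acid-mediated double cyclisation of a 2,8-dihydroxy-5-ketone, built by two-fold alkylation of acetone dimethylhydrazone 20 with epoxide 19 (from (S)-epichlorohydrin 16) and (S)-propylene oxide 21.
5. Ring order: both spiroketal rings in one operation (fragment B); lactone ring by the oxa-Michael step (fragment A); the arene is bought; fragments are joined last.

The pseudo-enantiomer of the thiourea in step 8 is chosen to give the (R)-phthalide; the sense is checked on the first run (chiral HPLC, rotation).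

## Route

Step 1
Reactants: 1 3,5-dimethoxybenzaldehyde
Product: 2 2-bromo-3,5-dimethoxybenzaldehyde
Conditions: NBS, MeCN, rt
Reagents that add atoms: N-bromosuccinimide, BrN1C(=O)CCC1=O
Why: Electrophilic aromatic bromination goes to C2 (ortho to one OMe, para to the other), the site between the two OMe groups being more hindered.

Step 2
Reactants: 2 2-bromo-3,5-dimethoxybenzaldehyde
Product: 3 2-(2-bromo-3,5-dimethoxyphenyl)-1,3-dioxolane
Conditions: HOCH2CH2OH, p-TsOH (cat.), toluene, reflux, Dean–Stark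
Reagents that add atoms: ethylene glycol, OCCO
Why: Acid-catalysed acetalisation with removal of water masks the aldehyde for the lithiation.

Step 3
Reactants: 3 2-(2-bromo-3,5-dimethoxyphenyl)-1,3-dioxolane
Product: 6 tert-butyl 2-formyl-4,6-dimethoxybenzoate, via [2-(1,3-dioxolan-2-yl)-4,6-dimethoxyphenyl]lithium 4 (not isolated), via tert-butyl 2-(1,3-dioxolan-2-yl)-4,6-dimethoxybenzoate 5 (not isolated)
Conditions: n-BuLi, THF, −78 °C; Boc2O, −78 °C → rt; then 1 M aq. HCl, THF, rt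
Reagents that add atoms: di-tert-butyl dicarbonate, CC(C)(C)OC(=O)OC(=O)OC(C)(C)C; water, O
Why: Bromine–lithium exchange gives an aryllithium that Boc2O acylates to the hindered tert-butyl ester, and dilute acid then hydrolyses only the dioxolane (acetal hydrolysis).

Step 4
Reactants: 7 bromoacetyl bromide
Product: 8 S-ethyl 2-bromoethanethioate
Conditions: EtSH, pyridine, CH2Cl2, 0 °C
Reagents that add atoms: ethanethiol, CCS
Why: Nucleophilic acyl substitution occurs at the acid bromide, which is far more electrophilic than the alkyl bromide at 0 °C.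

Step 5
Reactants: 8 S-ethyl 2-bromoethanethioate
Product: 10 S-ethyl 2-(triphenyl-λ5-phosphanylidene)ethanethioate, via [2-(ethylsulfanyl)-2-oxoethyl]triphenylphosphonium bromide 9 (not isolated)
Conditions: PPh3, toluene, rt; then aq. Na2CO3, CH2Cl2
Reagents that add atoms: triphenylphosphine, c1ccc(cc1)P(c1ccccc1)c1ccccc1
Why: SN2 quaternisation of PPh3 followed by deprotonation of the acidic α-CH2 gives the stabilised ylide.

Step 6
Reactants: 6 tert-butyl 2-formyl-4,6-dimethoxybenzoate; 10 S-ethyl 2-(triphenyl-λ5-phosphanylidene)ethanethioate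
Product: 11 tert-butyl 2-[(1E)-3-(ethylsulfanyl)-3-oxoprop-1-en-1-yl]-4,6-dimethoxybenzoate
Conditions: toluene, 80 °C
Reagents that add atoms: none
Why: Wittig olefination with a stabilised ylide gives the (E)-enoyl thioester.

Step 7
Reactants: 11 tert-butyl 2-[(1E)-3-(ethylsulfanyl)-3-oxoprop-1-en-1-yl]-4,6-dimethoxybenzoate
Product: 12 2-[(1E)-3-(ethylsulfanyl)-3-oxoprop-1-en-1-yl]-4,6-dimethoxybenzoic acid
Conditions: TFA–CH2Cl2 (1:3), 0 °C → rt; toluene azeotrope
Reagents that add atoms: none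
Why: Acidolysis of the tert-butyl ester (loss of isobutene) frees the carboxylic acid without any base, so no carboxylate is formed that could close the ring racemically.

Step 8
Reactants: 12 2-[(1E)-3-(ethylsulfanyl)-3-oxoprop-1-en-1-yl]-4,6-dimethoxybenzoic acid
Product: 13 S-ethyl [(1R)-4,6-dimethoxy-3-oxo-1,3-dihydro-2-benzofuran-1-yl]ethanethioate
Conditions: 9-amino-9-deoxy-epi-quinine or -epi-quinidine 3,5-(CF3)2C6H3-thiourea (10 mol%, the pseudo-enantiomer that gives (R)-13), toluene, 0 °C → rt; recrystallise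
Reagents that add atoms: none
Why: Enantioselective intramolecular oxa-Michael addition (5-exo-trig): the quinuclidine deprotonates the acid while the thiourea binds the thioester, so the carboxylate adds to one face of the β-carbon and sets C3 as R.

Step 9
Reactants: 13 S-ethyl [(1R)-4,6-dimethoxy-3-oxo-1,3-dihydro-2-benzofuran-1-yl]ethanethioate
Product: 14 [(1R)-4,6-dimethoxy-3-oxo-1,3-dihydro-2-benzofuran-1-yl]acetaldehyde
Conditions: Et3SiH, 10% Pd/C, acetone, rt
Reagents that add atoms: none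
Why: Fukuyama reduction converts only the thioester to the aldehyde under neutral conditions, leaving the lactone and C3 untouched.

Step 10
Reactants: 15 (3-bromopropoxy)(tert-butyl)dimethylsilane; 16 (S)-epichlorohydrin
Product: 18 (2S)-6-[(tert-butyldimethylsilyl)oxy]-1-chlorohexan-2-ol, via {3-[(tert-butyldimethylsilyl)oxy]propyl}magnesium bromide 17 (not isolated)
Conditions: Mg, THF; then CuI (10 mol%), 16, THF, −40 → 0 °C
Reagents that add atoms: none
Why: Grignard formation and copper-catalysed SN2 opening of the epoxide at its CH2 terminus leave the stereocentre of 16 untouched, giving the (S)-chlorohydrin.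

Step 11
Reactants: 18 (2S)-6-[(tert-butyldimethylsilyl)oxy]-1-chlorohexan-2-ol
Product: 19 tert-butyldimethyl{4-[(2S)-oxiran-2-yl]butoxy}silane
Conditions: K2CO3, MeOH, rt
Reagents that add atoms: none
Why: Intramolecular Williamson closure displaces chloride at CH2Cl, so the carbinol centre is not involved and the epoxide is (S).

Step 12
Reactants: 20 acetone N,N-dimethylhydrazone; 19 tert-butyldimethyl{4-[(2S)-oxiran-2-yl]butoxy}silane; 21 (S)-propylene oxide
Product: 25 (2S,8S)-12-[(tert-butyldimethylsilyl)oxy]-5-(2,2-dimethylhydrazinylidene)dodecane-2,8-diol, via lithiated acetone N,N-dimethylhydrazone 22 (not isolated), via lithium (5S)-9-[(tert-butyldimethylsilyl)oxy]-2-(2,2-dimethylhydrazinylidene)nonan-5-olate 23 (not isolated), via the C1-lithiated derivative of 23 24 (not isolated)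
Conditions: 20, n-BuLi, THF, −78 → 0 °C; 19, −78 °C → rt; n-BuLi, −78 → 0 °C; 21 (excess), 0 °C → rt; aq. NH4Cl
Reagents that add atoms: none
Why: Two successive hydrazone azaenolate alkylations (Corey–Enders type), each an SN2 attack at an epoxide CH2 with the second deprotonation at the remaining methyl, carry both (S)-carbinol centres over unchanged from the epoxides.

Step 13
Reactants: 25 (2S,8S)-12-[(tert-butyldimethylsilyl)oxy]-5-(2,2-dimethylhydrazinylidene)dodecane-2,8-diol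
Product: 28 4-[(2S,5RS,7S)-7-methyl-1,6-dioxaspiro[4.4]nonan-2-yl]butan-1-ol, via (2S,8S)-12-[(tert-butyldimethylsilyl)oxy]-2,8-dihydroxydodecan-5-one 26 (not isolated), via tert-butyldimethyl{4-[(2S,5RS,7S)-7-methyl-1,6-dioxaspiro[4.4]nonan-2-yl]butoxy}silane 27 (not isolated)
Conditions: 2 M aq. HCl, THF, rt
Reagents that add atoms: none
Why: Hydrazone hydrolysis, spontaneous thermodynamic spiroketalisation of the bis(γ-hydroxy) ketone and silyl ether cleavage occur in one pot; C2 and C7 stay S, and the spiro centre forms as a roughly 1:1 epimer mixture.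

Step 14
Reactants: 28 4-[(2S,5RS,7S)-7-methyl-1,6-dioxaspiro[4.4]nonan-2-yl]butan-1-ol
Product: 29 5-({4-[(2S,5RS,7S)-7-methyl-1,6-dioxaspiro[4.4]nonan-2-yl]butyl}sulfanyl)-1-phenyl-1H-tetrazole
Conditions: 1-phenyl-1H-tetrazole-5-thiol, PPh3, DIAD, THF, 0 °C → rt
Reagents that add atoms: 1-phenyl-1H-tetrazole-5-thiol, Sc1nnnn1-c1ccccc1
Why: Mitsunobu thioetherification of the primary alcohol with the acidic thiol.

Step 15
Reactants: 29 5-({4-[(2S,5RS,7S)-7-methyl-1,6-dioxaspiro[4.4]nonan-2-yl]butyl}sulfanyl)-1-phenyl-1H-tetrazole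
Product: 30 5-({4-[(2S,5RS,7S)-7-methyl-1,6-dioxaspiro[4.4]nonan-2-yl]butyl}sulfonyl)-1-phenyl-1H-tetrazole
Conditions: mCPBA (2.5 equiv), NaHCO3, CH2Cl2, 0 °C → rt
Reagents that add atoms: meta-chloroperoxybenzoic acid, OOC(=O)c1cccc(Cl)c1
Why: Buffered peracid oxidation takes the sulfide through the sulfoxide to the sulfone without harming the ketal.

Step 16
Reactants: 30 5-({4-[(2S,5RS,7S)-7-methyl-1,6-dioxaspiro[4.4]nonan-2-yl]butyl}sulfonyl)-1-phenyl-1H-tetrazole
Product: 31 5-({4-[(2S,5R,7S)-7-methyl-1,6-dioxaspiro[4.4]nonan-2-yl]butyl}sulfonyl)-1-phenyl-1H-tetrazole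
Conditions: prep. HPLC (SiO2, hexane–EtOAc); unwanted 5S-rich fraction of 30: CSA (5 mol%), CH2Cl2, rt, then re-separate (2–3 cycles)
Reagents that add atoms: none
Why: Acid-catalysed spiroketal epimerisation (ring opening to the oxocarbenium ion and reclosure) interconverts only C5, so separating the diastereomers and recycling the unwanted one funnels the material into the 5R epimer.

Step 17
Reactants: 31 5-({4-[(2S,5R,7S)-7-methyl-1,6-dioxaspiro[4.4]nonan-2-yl]butyl}sulfonyl)-1-phenyl-1H-tetrazole; 14 [(1R)-4,6-dimethoxy-3-oxo-1,3-dihydro-2-benzofuran-1-yl]acetaldehyde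
Product: 33 (3R)-5,7-dimethoxy-3-{6-[(2S,5R,7S)-7-methyl-1,6-dioxaspiro[4.4]nonan-2-yl]hex-2-en-1-yl}-2-benzofuran-1(3H)-one (E/Z mixture), via the potassium α-sulfonyl carbanion of 31 32 (not isolated)
Conditions: 31, KHMDS, THF, −78 °C; then 14, −78 °C → rt; aq. NH4Cl
Reagents that add atoms: none
Why: Julia–Kocienski olefination (addition, Smiles rearrangement, loss of SO2 and tetrazolone) with the pre-formed carbanion added to the aldehyde at −78 °C, so addition outruns enolisation; the alkene geometry is irrelevant.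

Step 18
Reactants: 33 (3R)-5,7-dimethoxy-3-{6-[(2S,5R,7S)-7-methyl-1,6-dioxaspiro[4.4]nonan-2-yl]hex-2-en-1-yl}-2-benzofuran-1(3H)-one
Product: 34 (3R)-5,7-dimethoxy-3-{6-[(2S,5R,7S)-7-methyl-1,6-dioxaspiro[4.4]nonan-2-yl]hexyl}-2-benzofuran-1(3H)-one
Conditions: H2 (1 atm), PtO2, EtOAc, rt
Reagents that add atoms: none
Why: Heterogeneous catalytic hydrogenation saturates the isolated alkene under neutral conditions (Pt rather than Pd to avoid hydrogenolysis of the benzylic lactone C–O bond) and touches no stereocentre.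

## Compound list

1 | 3,5-dimethoxybenzaldehyde | COc1cc(OC)cc(C=O)c1 | starting material
2 | 2-bromo-3,5-dimethoxybenzaldehyde | COc1cc(OC)c(Br)c(C=O)c1 | intermediate
3 | 2-(2-bromo-3,5-dimethoxyphenyl)-1,3-dioxolane | COc1cc(OC)c(Br)c(C2OCCO2)c1 | intermediate
4 | [2-(1,3-dioxolan-2-yl)-4,6-dimethoxyphenyl]lithium | COc1cc(OC)c([Li])c(C2OCCO2)c1 | intermediate
5 | tert-butyl 2-(1,3-dioxolan-2-yl)-4,6-dimethoxybenzoate | COc1cc(OC)c(C(=O)OC(C)(C)C)c(C2OCCO2)c1 | intermediate
6 | tert-butyl 2-formyl-4,6-dimethoxybenzoate | COc1cc(OC)c(C(=O)OC(C)(C)C)c(C=O)c1 | intermediate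
7 | bromoacetyl bromide | BrCC(Br)=O | starting material
8 | S-ethyl 2-bromoethanethioate | CCSC(=O)CBr | intermediate
9 | [2-(ethylsulfanyl)-2-oxoethyl]triphenylphosphonium bromide | CCSC(=O)C[P+](c1ccccc1)(c1ccccc1)c1ccccc1.[Br-] | intermediate
10 | S-ethyl 2-(triphenyl-λ5-phosphanylidene)ethanethioate | CCSC(=O)C=P(c1ccccc1)(c1ccccc1)c1ccccc1 | intermediate
11 | tert-butyl 2-[(1E)-3-(ethylsulfanyl)-3-oxoprop-1-en-1-yl]-4,6-dimethoxybenzoate | CCSC(=O)/C=C/c1cc(OC)cc(OC)c1C(=O)OC(C)(C)C | intermediate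
12 | 2-[(1E)-3-(ethylsulfanyl)-3-oxoprop-1-en-1-yl]-4,6-dimethoxybenzoic acid | CCSC(=O)/C=C/c1cc(OC)cc(OC)c1C(=O)O | intermediate
13 | S-ethyl [(1R)-4,6-dimethoxy-3-oxo-1,3-dihydro-2-benzofuran-1-yl]ethanethioate, i.e. (R)-3-[2-(ethylsulfanyl)-2-oxoethyl]-5,7-dimethoxyphthalide | COc1cc(OC)c2c(c1)[C@@H](CC(=O)SCC)OC2=O | intermediate
14 | [(1R)-4,6-dimethoxy-3-oxo-1,3-dihydro-2-benzofuran-1-yl]acetaldehyde, i.e. (R)-5,7-dimethoxy-3-(2-oxoethyl)phthalide | COc1cc(OC)c2c(c1)[C@@H](CC=O)OC2=O | intermediate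
15 | (3-bromopropoxy)(tert-butyl)dimethylsilane | CC(C)(C)[Si](C)(C)OCCCBr | starting material
16 | (S)-epichlorohydrin, (2S)-2-(chloromethyl)oxirane | ClC[C@@H]1CO1 | starting material
17 | {3-[(tert-butyldimethylsilyl)oxy]propyl}magnesium bromide | CC(C)(C)[Si](C)(C)OCCC[Mg]Br | intermediate
18 | (2S)-6-[(tert-butyldimethylsilyl)oxy]-1-chlorohexan-2-ol | CC(C)(C)[Si](C)(C)OCCCC[C@H](O)CCl | intermediate
19 | tert-butyldimethyl{4-[(2S)-oxiran-2-yl]butoxy}silane | CC(C)(C)[Si](C)(C)OCCCC[C@H]1CO1 | intermediate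
20 | acetone N,N-dimethylhydrazone | CC(C)=NN(C)C | starting material
21 | (S)-propylene oxide, (2S)-2-methyloxirane | C[C@H]1CO1 | starting material
22 | lithiated acetone N,N-dimethylhydrazone (azaenolate) | [Li]CC(C)=NN(C)C | intermediate
23 | lithium (5S)-9-[(tert-butyldimethylsilyl)oxy]-2-(2,2-dimethylhydrazinylidene)nonan-5-olate | CC(=NN(C)C)CC[C@@H](O[Li])CCCCO[Si](C)(C)C(C)(C)C | intermediate
24 | C1-lithiated derivative of 23 (alkoxide azaenolate) | [Li]CC(=NN(C)C)CC[C@@H](O[Li])CCCCO[Si](C)(C)C(C)(C)C | intermediate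
25 | (2S,8S)-12-[(tert-butyldimethylsilyl)oxy]-5-(2,2-dimethylhydrazinylidene)dodecane-2,8-diol | C[C@H](O)CCC(=NN(C)C)CC[C@@H](O)CCCCO[Si](C)(C)C(C)(C)C | intermediate
26 | (2S,8S)-12-[(tert-butyldimethylsilyl)oxy]-2,8-dihydroxydodecan-5-one | C[C@H](O)CCC(=O)CC[C@@H](O)CCCCO[Si](C)(C)C(C)(C)C | intermediate
27 | tert-butyldimethyl{4-[(2S,5RS,7S)-7-methyl-1,6-dioxaspiro[4.4]nonan-2-yl]butoxy}silane (C5 epimer mixture) | CC(C)(C)[Si](C)(C)OCCCC[C@H]1CCC2(CC[C@H](C)O2)O1 | intermediate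
28 | 4-[(2S,5RS,7S)-7-methyl-1,6-dioxaspiro[4.4]nonan-2-yl]butan-1-ol (C5 epimer mixture) | OCCCC[C@H]1CCC2(CC[C@H](C)O2)O1 | intermediate
29 | 5-({4-[(2S,5RS,7S)-7-methyl-1,6-dioxaspiro[4.4]nonan-2-yl]butyl}sulfanyl)-1-phenyl-1H-tetrazole (C5 epimer mixture) | c1ccccc1-n1nnnc1SCCCC[C@H]1CCC2(CC[C@H](C)O2)O1 | intermediate
30 | 5-({4-[(2S,5RS,7S)-7-methyl-1,6-dioxaspiro[4.4]nonan-2-yl]butyl}sulfonyl)-1-phenyl-1H-tetrazole (C5 epimer mixture) | O=S(=O)(CCCC[C@H]1CCC2(CC[C@H](C)O2)O1)c1nnnn1-c1ccccc1 | intermediate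
31 | 5-({4-[(2S,5R,7S)-7-methyl-1,6-dioxaspiro[4.4]nonan-2-yl]butyl}sulfonyl)-1-phenyl-1H-tetrazole | O=S(=O)(CCCC[C@H]1CC[C@@]2(CC[C@H](C)O2)O1)c1nnnn1-c1ccccc1 | intermediate
32 | potassium α-sulfonyl carbanion of 31 | [K]C(CCC[C@H]1CC[C@@]2(CC[C@H](C)O2)O1)S(=O)(=O)c1nnnn1-c1ccccc1 | intermediate
33 | (3R)-5,7-dimethoxy-3-{6-[(2S,5R,7S)-7-methyl-1,6-dioxaspiro[4.4]nonan-2-yl]hex-2-en-1-yl}-2-benzofuran-1(3H)-one (E/Z mixture) | COc1cc(OC)c2c(c1)[C@@H](CC=CCCC[C@H]1CC[C@@]3(CC[C@H](C)O3)O1)OC2=O | intermediate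
34 | (3R)-5,7-dimethoxy-3-{6-[(2S,5R,7S)-7-methyl-1,6-dioxaspiro[4.4]nonan-2-yl]hexyl}-2-benzofuran-1(3H)-one | COc1cc(OC)c2c(c1)[C@@H](CCCCCC[C@H]1CC[C@@]3(CC[C@H](C)O3)O1)OC2=O | target

## Step count and risks

Total step count: 18.
Longest linear sequence: 9 steps (1, 2, 3, 6, 7, 8, 9, 17, 18; equally 10–18). The ylide branch (4, 5) joins at step 6.

The three steps most likely to fail:

Step 8 (oxa-Michael). The enantioselectivity may be inadequate for this electron-rich, ortho-substituted acid, or some racemic closure may occur before the catalyst is added. The fallback sets out from 6. Brown allylation with (+)-Ipc2B(allyl) (Et2O, −78 °C; NaOH/H2O2) gives tert-butyl 2-[(1R)-1-hydroxybut-3-en-1-yl]-4,6-dimethoxybenzoate F1. TFA in CH2Cl2 then lactonises it to (3R)-5,7-dimethoxy-3-(prop-2-en-1-yl)-2-benzofuran-1(3H)-one F2. Ozonolysis (O3, CH2Cl2, −78 °C; PPh3) cleaves the terminal alkene and comes back to the route at 14. Here the C3 centre comes from the reagent-controlled allylation instead of the conjugate addition.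

Step 16 (spiro-epimer resolution). The two C5 epimers of the small sulfone may not separate on a preparative scale. The fallback sets out from mixture 30 and moves the resolution to the end. Julia–Kocienski coupling of 30 with 14 gives (3R)-5,7-dimethoxy-3-{6-[(2S,5RS,7S)-7-methyl-1,6-dioxaspiro[4.4]nonan-2-yl]hex-2-en-1-yl}-2-benzofuran-1(3H)-one F3. Hydrogenation (H2, PtO2) gives 34 together with its spiro epimer (3R)-5,7-dimethoxy-3-{6-[(2S,5S,7S)-7-methyl-1,6-dioxaspiro[4.4]nonan-2-yl]hexyl}-2-benzofuran-1(3H)-one F4. These larger, UV-active diastereomers are separated by preparative HPLC, and F4 is re-equilibrated with PPTS in CH2Cl2 and recycled, so the fallback comes back at 34.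

Step 17 (Julia–Kocienski coupling). Aldehyde 14 has an acidic α-CH2 with the lactone oxygen in the β-position, so the basic carbanion may open the lactone by E1cB elimination or racemise C3. The fallback sets out from 31 and joins the fragments without base. Julia methylenation of 31 (KHMDS, THF, −78 °C; monomeric formaldehyde) gives (2S,5R,7S)-2-methyl-7-(pent-4-en-1-yl)-1,6-dioxaspiro[4.4]nonane F5. Cross-metathesis of F5 with (3R)-5,7-dimethoxy-3-(prop-2-en-1-yl)-2-benzofuran-1(3H)-one F2 (made from 6 as in the first fallback; Hoveyda–Grubbs II, CH2Cl2, 40 °C) comes back to the route at 33, which is hydrogenated as in step 18.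

## Further compounds

F1 | step 8 | tert-butyl 2-[(1R)-1-hydroxybut-3-en-1-yl]-4,6-dimethoxybenzoate | COc1cc(OC)c(C(=O)OC(C)(C)C)c(c1)[C@@H](CC=C)O
F2 | step 8 | (3R)-5,7-dimethoxy-3-(prop-2-en-1-yl)-2-benzofuran-1(3H)-one | COc1cc(OC)c2c(c1)[C@@H](CC=C)OC2=O
F3 | step 16 | (3R)-5,7-dimethoxy-3-{6-[(2S,5RS,7S)-7-methyl-1,6-dioxaspiro[4.4]nonan-2-yl]hex-2-en-1-yl}-2-benzofuran-1(3H)-one (C5 epimer mixture) | COc1cc(OC)c2c(c1)[C@@H](CC=CCCC[C@H]1CCC3(CC[C@H](C)O3)O1)OC2=O
F4 | step 16 | (3R)-5,7-dimethoxy-3-{6-[(2S,5S,7S)-7-methyl-1,6-dioxaspiro[4.4]nonan-2-yl]hexyl}-2-benzofuran-1(3H)-one | COc1cc(OC)c2c(c1)[C@@H](CCCCCC[C@H]1CC[C@]3(CC[C@H](C)O3)O1)OC2=O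
F5 | step 17 | (2S,5R,7S)-2-methyl-7-(pent-4-en-1-yl)-1,6-dioxaspiro[4.4]nonane | C=CCCC[C@H]1CC[C@@]2(CC[C@H](C)O2)O1
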